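**Plan**
- Retrosynthesis: the two gallate esters at O7 and O4' are cut first, then the O1–C8a aryl ether of ring C, then C2–C1' (aryl Grignard plus N-methoxy-N-methylamide) and C3–C4 (glycolate enolate plus ring A benzylic bromide).
- Enabling feature: C8a of ring A is ortho to the C4 methylene, so a bromine at C8a and the benzylic C2 hydroxyl of an open 1,3-diarylpropane chain can be joined as O1–C8a, closing ring C last without breaking a bond at C2 or C3.
- Forward order: ring A benzylic bromide → C3–C4 by auxiliary-controlled alkylation → C2–C1' by Grignard addition → ketone reduction → ring C closure → desilylation, double galloylation, hydrogenolysis.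
- Stereochemistry: C3 (S) comes from alkylation of the (R)-4-benzyl-oxazolidinone glycolate; C2 (R) comes from chelation-controlled Zn(BH4)2 reduction of the α-benzyloxy ketone (anti); closure at oxygen keeps both, giving the 2,3-trans flavan.
- Protecting groups: benzyl on O3, O5, O3' and the gallate oxygens (all removed at the end); triisopropylsilyl on O7 and O4', the two sites to be acylated.

Key step: step 13

Assumption: 3,4,5-tris(benzyloxy)benzoic acid, the perbenzylated form of gallic acid, is taken as a purchased starting material.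

**Step 1**
Reactants: 1 5-bromoresorcinol
Product: 3 2-bromo-4,6-dihydroxybenzaldehyde, via aryl iminium chloride 2 (not isolated)
Conditions: POCl3, DMF, MeCN, 0 °C → rt; then H2O, 50 °C
Reagents that add atoms: N,N-dimethylformamide CN(C)C=O; water O
Why: Vilsmeier–Haack formylation of a resorcinol goes para to one hydroxyl and ortho to the other (as known for orcinol) rather than between the two hydroxyls, so attack should occur next to bromine, and hydrolysis of iminium salt 2 frees the aldehyde.

**Step 2**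
Reactants: 3 2-bromo-4,6-dihydroxybenzaldehyde
Product: 4 2-bromo-6-hydroxy-4-(triisopropylsilyloxy)benzaldehyde
Conditions: TIPSCl (1.05 equiv), imidazole, CH2Cl2, 0 °C
Reagents that add atoms: triisopropylsilyl chloride CC(C)[Si](Cl)(C(C)C)C(C)C
Why: Regioselective silylation should mark only the future O7, because the hydroxyl para to the formyl group is the more acidic and unhindered one while the ortho hydroxyl is held in a hydrogen bond to the carbonyl.

**Step 3**
Reactants: 4 2-bromo-6-hydroxy-4-(triisopropylsilyloxy)benzaldehyde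
Product: 5 2-(benzyloxy)-6-bromo-4-(triisopropylsilyloxy)benzaldehyde
Conditions: BnOH, PPh3, DIAD, THF, 0 °C → rt
Reagents that add atoms: benzyl alcohol OCc1ccccc1
Why: Mitsunobu etherification benzylates the remaining acidic phenol under neutral conditions, avoiding the base-induced loss or migration of the aryl silyl ether that carbonate and benzyl bromide could cause.

**Step 4**
Reactants: 5 2-(benzyloxy)-6-bromo-4-(triisopropylsilyloxy)benzaldehyde
Product: 6 [2-(benzyloxy)-6-bromo-4-(triisopropylsilyloxy)phenyl]methanol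
Conditions: NaBH4, MeOH/THF, 0 °C
Reagents that add atoms: none
Why: Borohydride reduction of the aromatic aldehyde gives the benzylic alcohol and leaves the aryl bromide, the benzyl ether and the hindered silyl ether untouched.

**Step 5**
Reactants: 6 [2-(benzyloxy)-6-bromo-4-(triisopropylsilyloxy)phenyl]methanol
Product: 7 1-(benzyloxy)-3-bromo-2-(bromomethyl)-5-(triisopropylsilyloxy)benzene
Conditions: CBr4, PPh3, CH2Cl2, 0 °C; used at once
Reagents that add atoms: carbon tetrabromide BrC(Br)(Br)Br
Why: Appel bromination converts the primary benzylic alcohol into the bromide under neutral, cold conditions, which suits an electron-rich benzylic bromide that should not be stored.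

**Step 6**
Reactants: 8 benzyloxyacetic acid; 9 (R)-4-benzyl-2-oxazolidinone
Product: 11 (R)-4-benzyl-3-[2-(benzyloxy)acetyl]oxazolidin-2-one, via mixed pivalic anhydride 10 (not isolated)
Conditions: PivCl, Et3N, THF, −20 °C; then 9, LiCl, −20 °C → rt
Reagents that add atoms: none
Why: Mixed-anhydride N-acylation should work because the oxazolidinone, activated by LiCl and Et3N, attacks the unhindered glycolyl carbonyl of anhydride 10 rather than the pivaloyl carbonyl.

**Step 7**
Reactants: 11 (R)-4-benzyl-3-[2-(benzyloxy)acetyl]oxazolidin-2-one; 7 1-(benzyloxy)-3-bromo-2-(bromomethyl)-5-(triisopropylsilyloxy)benzene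
Product: 13 (R)-4-benzyl-3-{(S)-2-(benzyloxy)-3-[2-(benzyloxy)-6-bromo-4-(triisopropylsilyloxy)phenyl]propanoyl}oxazolidin-2-one, via sodium enolate 12 (not isolated)
Conditions: NaN(SiMe3)2, THF, −78 °C; then 7, −78 → −45 °C
Reagents that add atoms: none
Why: In this Evans asymmetric alkylation the sodium-chelated (Z)-enolate 12 is shielded on one face by the C4 benzyl group of the (R)-auxiliary, so the benzylic bromide enters from the other face and sets the future C3 as S.

**Step 8**
Reactants: 13 (R)-4-benzyl-3-{(S)-2-(benzyloxy)-3-[2-(benzyloxy)-6-bromo-4-(triisopropylsilyloxy)phenyl]propanoyl}oxazolidin-2-one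
Product: 14 (S)-2-(benzyloxy)-3-[2-(benzyloxy)-6-bromo-4-(triisopropylsilyloxy)phenyl]-N-methoxy-N-methylpropanamide
Conditions: MeONHMe·HCl, AlMe3, CH2Cl2, −15 °C → rt
Reagents that add atoms: N,O-dimethylhydroxylamine hydrochloride CNOC.Cl
Why: Weinreb aluminium-amide transamination opens the exocyclic imide carbonyl, helped by coordination of the α-benzyloxy oxygen to aluminium, and releases the auxiliary without touching the α-stereocentre.

**Step 9**
Reactants: 15 2-(benzyloxy)phenol
Product: 16 2-(benzyloxy)-4-bromophenol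
Conditions: NBS, MeCN, 0 °C
Reagents that add atoms: N-bromosuccinimide O=C1CCC(=O)N1Br
Why: Electrophilic aromatic bromination takes place para to the free hydroxyl, the strongest activating group, as in the bromination of guaiacol.

**Step 10**
Reactants: 16 2-(benzyloxy)-4-bromophenol
Product: 17 [2-(benzyloxy)-4-bromophenoxy]triisopropylsilane
Conditions: TIPSCl, imidazole, DMF, rt
Reagents that add atoms: triisopropylsilyl chloride CC(C)[Si](Cl)(C(C)C)C(C)C
Why: Standard imidazole-promoted silylation of a phenol gives a silyl ether that sits para to bromine, so later metalation cannot trigger an oxygen-to-carbon silyl shift.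

**Step 11**
Reactants: 17 [2-(benzyloxy)-4-bromophenoxy]triisopropylsilane; 14 (S)-2-(benzyloxy)-3-[2-(benzyloxy)-6-bromo-4-(triisopropylsilyloxy)phenyl]-N-methoxy-N-methylpropanamide
Product: 19 (S)-2-(benzyloxy)-1-[3-(benzyloxy)-4-(triisopropylsilyloxy)phenyl]-3-[2-(benzyloxy)-6-bromo-4-(triisopropylsilyloxy)phenyl]propan-1-one, via arylmagnesium bromide 18 (not isolated)
Conditions: 17, Mg, I2 (cat.), THF, 40 °C; then 14, THF, 0 °C; aq NH4Cl
Reagents that add atoms: none
Why: In this Weinreb ketone synthesis the Grignard reagent 18 adds once to the N-methoxy-N-methylamide and, unlike an aryllithium, should neither exchange with the ring A aryl bromide nor enolise the α-stereocentre.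

**Step 12**
Reactants: 19 (S)-2-(benzyloxy)-1-[3-(benzyloxy)-4-(triisopropylsilyloxy)phenyl]-3-[2-(benzyloxy)-6-bromo-4-(triisopropylsilyloxy)phenyl]propan-1-one
Product: 20 (1R,2S)-2-(benzyloxy)-1-[3-(benzyloxy)-4-(triisopropylsilyloxy)phenyl]-3-[2-(benzyloxy)-6-bromo-4-(triisopropylsilyloxy)phenyl]propan-1-ol
Conditions: Zn(BH4)2, Et2O, −20 → 0 °C
Reagents that add atoms: none
Why: In this chelation-controlled (Cram-chelate) reduction divalent zinc bridges the carbonyl and α-benzyloxy oxygens, and hydride attacks the face of the five-membered chelate that carries the α-hydrogen, which should give the anti (1R,2S) alcohol.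

**Step 13**
Reactants: 20 (1R,2S)-2-(benzyloxy)-1-[3-(benzyloxy)-4-(triisopropylsilyloxy)phenyl]-3-[2-(benzyloxy)-6-bromo-4-(triisopropylsilyloxy)phenyl]propan-1-ol
Product: 21 (2R,3S)-3,5,3'-tri-O-benzyl-7,4'-bis-O-(triisopropylsilyl)catechin
Conditions: Pd(OAc)2 (5 mol %), 2-(di-tert-butylphosphino)-1,1'-binaphthyl (6 mol %), Cs2CO3, toluene, 70 °C
Reagents that add atoms: none
Why: Pd(OAc)2 is reduced in the flask to a zerovalent palladium–phosphine complex that inserts into the C8a–Br bond of ring A; Cs2CO3 then deprotonates the C2 hydroxyl, the alkoxide displaces bromide on divalent palladium, and C–O reductive elimination forms O1–C8a and regenerates zerovalent palladium. The closest known reaction type is the Buchwald–Hartwig-type intramolecular etherification of aryl bromides carrying secondary alcohols, which gives chromans with this class of bulky di-tert-butyl biaryl phosphines. Ring C closes as a six-membered ring by reductive elimination from a seven-membered aryl(alkoxo)palladacycle, formally a 6-exo closure of oxygen onto the aryl carbon. No stereocentre is created: neither the C2–O nor the C3–O bond is broken, so the anti (1R,2S) chain of 20 maps directly onto the 2,3-trans (2R,3S) flavan. The step needs C–O reductive elimination to outrun β-hydride elimination of the benzylic alkoxide, which the bulky electron-rich phosphine should secure, and it needs coupling at the C2 oxygen only, which follows from O3 being benzylated so that 20 has one free hydroxyl and one aryl halide. The silyl and benzyl ethers should be inert to Cs2CO3 in dry toluene.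

**Step 14**
Reactants: 21 (2R,3S)-3,5,3'-tri-O-benzyl-7,4'-bis-O-(triisopropylsilyl)catechin
Product: 22 (2R,3S)-3,5,3'-tri-O-benzylcatechin
Conditions: Bu4NF, AcOH, THF, 0 °C
Reagents that add atoms: none
Why: Fluoride-mediated desilylation cleaves both aryl silyl ethers, and the acetic acid buffer keeps the freed phenols protonated so that a 4'-phenoxide cannot open ring C and scramble C2.

**Step 15**
Reactants: 22 (2R,3S)-3,5,3'-tri-O-benzylcatechin; 23 3,4,5-tris(benzyloxy)benzoic acid
Product: 24 (2R,3S)-3,5,3'-tri-O-benzyl-7,4'-bis-O-[3,4,5-tris(benzyloxy)benzoyl]catechin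
Conditions: 23 (2.4 equiv), EDC·HCl, DMAP (cat.), CH2Cl2, rt
Reagents that add atoms: none
Why: Steglich-type carbodiimide esterification acylates the only two free hydroxyls, the phenols at C7 and C4', since O3, O5 and O3' are benzylated.

**Step 16**
Reactants: 24 (2R,3S)-3,5,3'-tri-O-benzyl-7,4'-bis-O-[3,4,5-tris(benzyloxy)benzoyl]catechin
Product: 25 catechin 7,4'-di-O-gallate
Conditions: H2 (1 atm), Pd(OH)2 on carbon, THF/EtOAc, rt
Reagents that add atoms: none
Why: Catalytic hydrogenolysis removes all nine benzyl ethers under neutral conditions, and the aprotic, base-free medium is chosen so that the aryl gallate esters neither solvolyse nor migrate to the neighbouring 3'-hydroxyl.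

**Compound list**
1 | 5-bromoresorcinol | Oc1cc(O)cc(Br)c1 | starting material
2 | [(2-bromo-4,6-dihydroxyphenyl)methylidene]dimethylammonium chloride | C[N+](C)=Cc1c(O)cc(O)cc1Br.[Cl-] | intermediate
3 | 2-bromo-4,6-dihydroxybenzaldehyde | O=Cc1c(O)cc(O)cc1Br | intermediate
4 | 2-bromo-6-hydroxy-4-(triisopropylsilyloxy)benzaldehyde | O=Cc1c(O)cc(O[Si](C(C)C)(C(C)C)C(C)C)cc1Br | intermediate
5 | 2-(benzyloxy)-6-bromo-4-(triisopropylsilyloxy)benzaldehyde | O=Cc1c(OCc2ccccc2)cc(O[Si](C(C)C)(C(C)C)C(C)C)cc1Br | intermediate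
6 | [2-(benzyloxy)-6-bromo-4-(triisopropylsilyloxy)phenyl]methanol | OCc1c(OCc2ccccc2)cc(O[Si](C(C)C)(C(C)C)C(C)C)cc1Br | intermediate
7 | 1-(benzyloxy)-3-bromo-2-(bromomethyl)-5-(triisopropylsilyloxy)benzene | BrCc1c(OCc2ccccc2)cc(O[Si](C(C)C)(C(C)C)C(C)C)cc1Br | intermediate
8 | benzyloxyacetic acid | OC(=O)COCc1ccccc1 | starting material
9 | (R)-4-benzyl-2-oxazolidinone | O=C1N[C@H](Cc2ccccc2)CO1 | starting material
10 | 2-(benzyloxy)acetic pivalic anhydride | CC(C)(C)C(=O)OC(=O)COCc1ccccc1 | intermediate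
11 | (R)-4-benzyl-3-[2-(benzyloxy)acetyl]oxazolidin-2-one | O=C(COCc1ccccc1)N1[C@H](Cc2ccccc2)COC1=O | intermediate
12 | sodium (Z)-2-(benzyloxy)-1-[(R)-4-benzyl-2-oxooxazolidin-3-yl]ethen-1-olate | [Na+].[O-]/C(=C\OCc1ccccc1)N1[C@H](Cc2ccccc2)COC1=O | intermediate
13 | (R)-4-benzyl-3-{(S)-2-(benzyloxy)-3-[2-(benzyloxy)-6-bromo-4-(triisopropylsilyloxy)phenyl]propanoyl}oxazolidin-2-one | O=C([C@@H](OCc1ccccc1)Cc1c(Br)cc(O[Si](C(C)C)(C(C)C)C(C)C)cc1OCc1ccccc1)N1[C@H](Cc2ccccc2)COC1=O | intermediate
14 | (S)-2-(benzyloxy)-3-[2-(benzyloxy)-6-bromo-4-(triisopropylsilyloxy)phenyl]-N-methoxy-N-methylpropanamide | CON(C)C(=O)[C@@H](OCc1ccccc1)Cc1c(Br)cc(O[Si](C(C)C)(C(C)C)C(C)C)cc1OCc1ccccc1 | intermediate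
15 | 2-(benzyloxy)phenol | Oc1ccccc1OCc1ccccc1 | starting material
16 | 2-(benzyloxy)-4-bromophenol | Oc1ccc(Br)cc1OCc1ccccc1 | intermediate
17 | [2-(benzyloxy)-4-bromophenoxy]triisopropylsilane | CC(C)[Si](Oc1ccc(Br)cc1OCc1ccccc1)(C(C)C)C(C)C | intermediate
18 | [3-(benzyloxy)-4-(triisopropylsilyloxy)phenyl]magnesium bromide | Br[Mg]c1ccc(O[Si](C(C)C)(C(C)C)C(C)C)c(OCc2ccccc2)c1 | intermediate
19 | (S)-2-(benzyloxy)-1-[3-(benzyloxy)-4-(triisopropylsilyloxy)phenyl]-3-[2-(benzyloxy)-6-bromo-4-(triisopropylsilyloxy)phenyl]propan-1-one | O=C(c1ccc(O[Si](C(C)C)(C(C)C)C(C)C)c(OCc2ccccc2)c1)[C@@H](OCc1ccccc1)Cc1c(Br)cc(O[Si](C(C)C)(C(C)C)C(C)C)cc1OCc1ccccc1 | intermediate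
20 | (1R,2S)-2-(benzyloxy)-1-[3-(benzyloxy)-4-(triisopropylsilyloxy)phenyl]-3-[2-(benzyloxy)-6-bromo-4-(triisopropylsilyloxy)phenyl]propan-1-ol (anti) | O[C@H](c1ccc(O[Si](C(C)C)(C(C)C)C(C)C)c(OCc2ccccc2)c1)[C@@H](OCc1ccccc1)Cc1c(Br)cc(O[Si](C(C)C)(C(C)C)C(C)C)cc1OCc1ccccc1 | intermediate
21 | (2R,3S)-3,5,3'-tri-O-benzyl-7,4'-bis-O-(triisopropylsilyl)catechin (2,3-trans) | CC(C)[Si](Oc1cc(OCc2ccccc2)c2c(c1)O[C@H](c1ccc(O[Si](C(C)C)(C(C)C)C(C)C)c(OCc3ccccc3)c1)[C@@H](OCc1ccccc1)C2)(C(C)C)C(C)C | intermediate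
22 | (2R,3S)-3,5,3'-tri-O-benzylcatechin | Oc1cc(OCc2ccccc2)c2c(c1)O[C@H](c1ccc(O)c(OCc3ccccc3)c1)[C@@H](OCc1ccccc1)C2 | intermediate
23 | 3,4,5-tris(benzyloxy)benzoic acid | OC(=O)c1cc(OCc2ccccc2)c(OCc2ccccc2)c(OCc2ccccc2)c1 | starting material
24 | (2R,3S)-3,5,3'-tri-O-benzyl-7,4'-bis-O-[3,4,5-tris(benzyloxy)benzoyl]catechin | O=C(Oc1cc(OCc2ccccc2)c2c(c1)O[C@H](c1ccc(OC(=O)c3cc(OCc4ccccc4)c(OCc4ccccc4)c(OCc4ccccc4)c3)c(OCc3ccccc3)c1)[C@@H](OCc1ccccc1)C2)c1cc(OCc2ccccc2)c(OCc2ccccc2)c(OCc2ccccc2)c1 | intermediate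
25 | catechin 7,4'-di-O-gallate, (2R,3S) | O=C(Oc1cc(O)c2c(c1)O[C@H](c1ccc(OC(=O)c3cc(O)c(O)c(O)c3)c(O)c1)[C@@H](O)C2)c1cc(O)c(O)c(O)c1 | target

Total step count: 16.
Longest linear sequence: 13 steps (steps 1–5, 7, 8, 11–16).

**Steps most likely to fail**

Step 13. After oxidative addition, the palladium alkoxide may lose the benzylic C2 hydrogen by β-hydride elimination faster than it forms the C–O bond, which would oxidise the alcohol back to the ketone and reduce the aryl halide. The fallback changes both the halide and the metal to a copper Ullmann-type closure, which has no comparable alkoxide β-hydride pathway. It sets out from 20: aromatic Finkelstein exchange (copper monoiodide CuI cat., NaI, trans-N,N'-dimethylcyclohexane-1,2-diamine, dioxane, 110 °C) would give the aryl iodide (1R,2S)-2-(benzyloxy)-1-[3-(benzyloxy)-4-(triisopropylsilyloxy)phenyl]-3-[2-(benzyloxy)-6-iodo-4-(triisopropylsilyloxy)phenyl]propan-1-ol F1. CuI with 3,4,7,8-tetramethyl-1,10-phenanthroline and Cs2CO3 in toluene at 110 °C would then close O1–C8a, again with retention at C2, and the route is rejoined at 21.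

Step 7. The electron-rich benzylic bromide may ionise and self-condense, and the glycolate enolate may decompose, before C-alkylation takes place. The fallback forms C3–C4 by an aldol addition to the stable aldehyde and then removes the benzylic oxygen; because aldol and alkylation use opposite enolate faces, the enantiomeric auxiliary is needed. It sets out from 5 (and 8). Acid 8 would be joined to (S)-4-benzyl-2-oxazolidinone as in step 6 to give (S)-4-benzyl-3-[2-(benzyloxy)acetyl]oxazolidin-2-one F2. Bu2BOTf and iPr2NEt in CH2Cl2 at −78 °C would convert it into the dibutylboron (Z)-enolate F3, which should add to aldehyde 5 through a closed chair transition state to give the syn aldol adduct (S)-4-benzyl-3-{(2S,3R)-2-(benzyloxy)-3-[2-(benzyloxy)-6-bromo-4-(triisopropylsilyloxy)phenyl]-3-hydroxypropanoyl}oxazolidin-2-one F4. Ionic reduction of the oxygen-stabilised benzylic alcohol (Et3SiH, CF3CO2H, CH2Cl2, 0 °C) would give (S)-4-benzyl-3-{(S)-2-(benzyloxy)-3-[2-(benzyloxy)-6-bromo-4-(triisopropylsilyloxy)phenyl]propanoyl}oxazolidin-2-one F5. Transamination under the conditions of step 8 rejoins the route at 14.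

Step 8. The aluminium amide may attack the ring carbonyl of the oxazolidinone instead of the hindered exocyclic carbonyl, opening the auxiliary instead of releasing it. The fallback separates cleavage and amide formation. It sets out from 13: LiOH and H2O2 in THF/H2O at 0 °C (brief exposure, which the hindered aryl silyl ether should tolerate) would give (S)-2-(benzyloxy)-3-[2-(benzyloxy)-6-bromo-4-(triisopropylsilyloxy)phenyl]propanoic acid F6. Coupling with MeONHMe·HCl (EDC·HCl, HOBt, iPr2NEt, CH2Cl2, 0 °C → rt) rejoins the route at 14.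

**Further compounds**
F1 | step 13 | (1R,2S)-2-(benzyloxy)-1-[3-(benzyloxy)-4-(triisopropylsilyloxy)phenyl]-3-[2-(benzyloxy)-6-iodo-4-(triisopropylsilyloxy)phenyl]propan-1-ol | O[C@H](c1ccc(O[Si](C(C)C)(C(C)C)C(C)C)c(OCc2ccccc2)c1)[C@@H](OCc1ccccc1)Cc1c(I)cc(O[Si](C(C)C)(C(C)C)C(C)C)cc1OCc1ccccc1
F2 | step 7 | (S)-4-benzyl-3-[2-(benzyloxy)acetyl]oxazolidin-2-one | O=C(COCc1ccccc1)N1[C@@H](Cc2ccccc2)COC1=O
F3 | step 7 | dibutylboron (Z)-enolate of F2 | CCCCB(CCCC)O/C(=C\OCc1ccccc1)N1[C@@H](Cc2ccccc2)COC1=O
F4 | step 7 | (S)-4-benzyl-3-{(2S,3R)-2-(benzyloxy)-3-[2-(benzyloxy)-6-bromo-4-(triisopropylsilyloxy)phenyl]-3-hydroxypropanoyl}oxazolidin-2-one | O=C([C@@H](OCc1ccccc1)[C@H](O)c1c(Br)cc(O[Si](C(C)C)(C(C)C)C(C)C)cc1OCc1ccccc1)N1[C@@H](Cc2ccccc2)COC1=O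
F5 | step 7 | (S)-4-benzyl-3-{(S)-2-(benzyloxy)-3-[2-(benzyloxy)-6-bromo-4-(triisopropylsilyloxy)phenyl]propanoyl}oxazolidin-2-one | O=C([C@@H](OCc1ccccc1)Cc1c(Br)cc(O[Si](C(C)C)(C(C)C)C(C)C)cc1OCc1ccccc1)N1[C@@H](Cc2ccccc2)COC1=O
F6 | step 8 | (S)-2-(benzyloxy)-3-[2-(benzyloxy)-6-bromo-4-(triisopropylsilyloxy)phenyl]propanoic acid | OC(=O)[C@@H](OCc1ccccc1)Cc1c(Br)cc(O[Si](C(C)C)(C(C)C)C(C)C)cc1OCc1ccccc1
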